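**Retrosynthetic overview**
- Target ⇒ 4′-oxomacrophorin A (primary allylic alcohol) + achiral 3-hydroxy-3-methylglutaric (HMG) anhydride; a catalyst-controlled desymmetrising acylation sets the HMG stereocentre last.
- Decalin ⇒ acyclic (E,E)-farnesyl epoxyquinone by a late-stage, chiral-Brønsted-acid-catalysed cationic bicyclisation (rings A and B in one operation, exocyclic alkene by proton loss).
- Epoxyquinone ⇒ p-quinone monoketal: the ketal leaves one enone with a free β-carbon, so a phase-transfer asymmetric epoxidation sets the first stereocentres regioselectively.
- Monoketal ⇒ ortho-farnesylated p-methoxyphenol ⇒ 5-hydroxy-2-methoxybenzaldehyde + (2E,6E)-farnesyl bromide.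
- Ring order: six-membered carbocycle (from the arene) → epoxide → decalin rings A then B.

Assumption: for each chiral catalyst (steps 4, 6, 7) the antipode or pseudo-enantiomer giving the drawn series is identified by running both; descriptors below are for the desired series.

**Step 1**
Reactants: 1, 5-hydroxy-2-methoxybenzaldehyde
Product: 2, 3-(hydroxymethyl)-4-methoxyphenol
Conditions: NaBH4, MeOH, 0 °C
Reagents that add atoms: none
Why: Chemoselective borohydride reduction of the aryl aldehyde; the phenol is untouched and no stereocentre is formed.

**Step 2**
Reactants: 2, 3-(hydroxymethyl)-4-methoxyphenol; 3, (2E,6E)-farnesyl bromide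
Product: 4, 5-(hydroxymethyl)-4-methoxy-2-[(2E,6E)-3,7,11-trimethyldodeca-2,6,10-trien-1-yl]phenol
Conditions: NaH (1.0 equiv), toluene/Et2O, 0 °C → rt; then 3, rt
Reagents that add atoms: none (the farnesyl unit comes from 3)
Why: ortho-C-Alkylation of an aggregated sodium phenoxide in a non-polar medium (SN2 at the primary allylic bromide, 2E geometry kept); the para position is blocked by OMe and only the ortho carbon para to CH2OH is unhindered, while one equivalent of base leaves the primary alcohol un-ionised.

**Step 3**
Reactants: 4
Product: 5, 5-(hydroxymethyl)-4,4-dimethoxy-2-[(2E,6E)-3,7,11-trimethyldodeca-2,6,10-trien-1-yl]cyclohexa-2,5-dien-1-one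
Conditions: PhI(OAc)2, NaHCO3, MeOH, 0 °C
Reagents that add atoms: methanol, CO
Why: Oxidative dearomatisation of a p-methoxyphenol to the p-quinone monoketal (methanol adds at the OMe-bearing carbon); this masks the carbonyl next to the CH2OH-bearing carbon so that only the farnesyl-bearing C2=C3 enone has an unsubstituted β-carbon.

**Step 4**
Reactants: 5
Product: 6, (1R,6S)-4-(hydroxymethyl)-5,5-dimethoxy-1-[(2E,6E)-3,7,11-trimethyldodeca-2,6,10-trien-1-yl]-7-oxabicyclo[4.1.0]hept-3-en-2-one (C1 = quaternary epoxide carbon carrying the farnesyl group, C6 = epoxide CH next to the ketal)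
Conditions: t-BuOOH, aq. NaOH, N-(9-anthracenylmethyl)cinchona ammonium salt (10 mol %; cinchonidinium or cinchoninium series, whichever gives 1R,6S), toluene, 0 °C
Reagents that add atoms: tert-butyl hydroperoxide, CC(C)(C)OO
Why: Weitz–Scheffer nucleophilic epoxidation under chiral phase-transfer (ion-pair) catalysis; the chiral ammonium–peroxide pair adds to one enantiotopic face of the only free β-carbon (C3) and enolate ring closure gives the cis-epoxide, setting the first two stereocentres on an achiral substrate.

**Step 5**
Reactants: 6
Product: 7, (1R,6S)-4-(hydroxymethyl)-1-[(2E,6E)-3,7,11-trimethyldodeca-2,6,10-trien-1-yl]-7-oxabicyclo[4.1.0]hept-3-ene-2,5-dione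
Conditions: montmorillonite K10, wet CH2Cl2, rt
Reagents that add atoms: water, O
Why: Mild solid-acid hydrolysis of the dimethyl ketal to the enedione; the α,β-epoxy ketone is resistant to acid opening and the isolated trisubstituted alkenes survive at rt, so the epoxide stereocentres are untouched.

**Step 6**
Reactants: 7
Product: 8, 4′-oxomacrophorin A, (1R,6S)-4-(hydroxymethyl)-1-{[(1S,4aS,8aS)-5,5,8a-trimethyl-2-methylidenedecahydronaphthalen-1-yl]methyl}-7-oxabicyclo[4.1.0]hept-3-ene-2,5-dione (trans-decalin; angular CH3 and the C1 side chain both β, H-4a α)
Conditions: confined chiral imidodiphosphorimidate (IDPi) Brønsted acid (5 mol %), (CF3)3COH/CHCl3, −30 °C, stopped at partial conversion with Et3N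
Reagents that add atoms: none
Why: Proposed new method: a catalyst-controlled proton-initiated bicyclisation of a farnesyl epoxy-enedione ending in selective loss of a methyl proton. The strongly acidic, confined IDPi protonates only the distal Me2C=CH (the proximal alkene is inductively deactivated by the epoxy-ketone). The pocket holds a chair–chair fold, so anti addition across the two E-alkenes gives the trans-decalin with an equatorial C1 side chain, and the chiral anion chooses the alkene face (1S,4aS,8aS; the epoxide is too remote to interfere). With no π- or OH-terminator, the tertiary cation at decalin C2 is reversibly capped by the neighbouring C2=O of the enedione as an equatorial six-membered oxocarbenium; only the methyl hydrogens are anti-periplanar to that C–O bond, so proton transfer to the IDPi anion gives the exocyclic alkene. Closest known reaction type: IDPi-catalysed enantioselective polyene cyclisation of homofarnesol (hydroxyl-terminated), and the biosynthetic late-stage cyclisation of this substrate class.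

**Step 7**
Reactants: 8; 9, 3-hydroxy-3-methylglutaric anhydride (4-hydroxy-4-methyloxane-2,6-dione)
Product: 10, 4′-oxomacrophorin D, the (3S)-3-hydroxy-3-methylglutaric acid mono-ester of the primary alcohol of 8 (epoxide carbon bearing the side chain R, epoxide CH S, decalin 1S,4aS,8aS)
Conditions: 9 (1.5 equiv), bifunctional cinchona squaramide (10 mol %; quinine or quinidine series, whichever gives 3S), MTBE, −20 °C; dilute acid work-up
Reagents that add atoms: none (the HMG unit comes from 9)
Why: Desymmetrising alcoholysis of a prochiral glutaric anhydride by bifunctional cinchona catalysis (quinuclidine activates the primary alcohol, the squaramide binds one enantiotopic carbonyl), giving the hemiester with free acid and setting C3 under catalyst control; this reaction class is established for 3-substituted glutaric anhydrides, but its use with 9 and a complex alcohol is an untested extension.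

**Compound list**
1 | 5-hydroxy-2-methoxybenzaldehyde | COc1ccc(O)cc1C=O | starting material
2 | 3-(hydroxymethyl)-4-methoxyphenol | COc1ccc(O)cc1CO | intermediate
3 | (2E,6E)-farnesyl bromide | CC(C)=CCC/C(C)=C/CC/C(C)=C/CBr | starting material
4 | 5-(hydroxymethyl)-4-methoxy-2-[(2E,6E)-farnesyl]phenol | CC(C)=CCC/C(C)=C/CC/C(C)=C/Cc1cc(OC)c(CO)cc1O | intermediate
5 | 5-(hydroxymethyl)-4,4-dimethoxy-2-[(2E,6E)-farnesyl]cyclohexa-2,5-dien-1-one | CC(C)=CCC/C(C)=C/CC/C(C)=C/CC1=CC(OC)(OC)C(CO)=CC1=O | intermediate
6 | (1R,6S)-1-[(2E,6E)-farnesyl]-4-(hydroxymethyl)-5,5-dimethoxy-7-oxabicyclo[4.1.0]hept-3-en-2-one | CC(C)=CCC/C(C)=C/CC/C(C)=C/C[C@@]12O[C@@H]1C(OC)(OC)C(CO)=CC2=O | intermediate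
7 | (1R,6S)-1-[(2E,6E)-farnesyl]-4-(hydroxymethyl)-7-oxabicyclo[4.1.0]hept-3-ene-2,5-dione | CC(C)=CCC/C(C)=C/CC/C(C)=C/C[C@@]12O[C@@H]1C(=O)C(CO)=CC2=O | intermediate
8 | 4′-oxomacrophorin A | C=C1CC[C@H]2C(C)(C)CCC[C@]2(C)[C@H]1C[C@@]12O[C@@H]1C(=O)C(CO)=CC2=O | intermediate
9 | 3-hydroxy-3-methylglutaric anhydride | CC1(O)CC(=O)OC(=O)C1 | starting material
10 | 4′-oxomacrophorin D | C=C1CC[C@H]2C(C)(C)CCC[C@]2(C)[C@H]1C[C@@]12O[C@@H]1C(=O)C(COC(=O)C[C@@](C)(O)CC(=O)O)=CC2=O | target

**Totals**
Total step count: 7. Longest linear sequence: 7 (1 → 10; 3 and 9 enter as purchased reagents).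

**Three steps most likely to fail**
1. Step 6 (proposed new method). Risks: proton loss may give the endocyclic Δ7 and Δ8(9) isomers, the product alkene may be re-protonated, and the epoxide or carbonyl oxygen may trap the cation. Fallback (known chemistry, different approach): build the decalin first and drop the late cyclisation.
   - Make the Wieland–Miescher ketone by proline catalysis from 2-methylcyclohexane-1,3-dione and methyl vinyl ketone.
   - Elaborate it by established steps to albicanal, with the exocyclic alkene installed by Wittig methylenation of the C8 ketone.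
   - Add the aryllithium from a bis-protected bromo derivative of 2, deoxygenate the benzylic position and deprotect to give the drimanyl analogue of 4.
   - Run steps 3–5 and 7 as written.
2. Step 7. Risks: weak discrimination of CH3 versus OH at the prochiral centre, and the amine sensitivity of the epoxyquinone. Fallback: prepare the hemiester separately and attach it.
   - Open 9 with 2-(trimethylsilyl)ethanol under cinchona catalysis to the (R)-hemiester and upgrade its ee by crystallising an amine salt.
   - Couple the free acid to 8 with a carbodiimide.
   - Remove the silylethyl ester with buffered fluoride (two extra steps in total).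
3. Step 4. Risk: moderate ee for an α-alkyl dienone under phase-transfer conditions. Minor epoxide enantiomer is in any case converted into a separable diastereomer in step 6. Fallback: run a racemic Weitz–Scheffer epoxidation (t-BuOOH/DBU) and resolve (±)-6 by lipase-catalysed kinetic acylation of its primary alcohol, carrying the (1R,6S) enantiomer forward.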